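Ring B is made in one benzannulation, and the rest of the route depends on it. Its skeleton is cut into a furan and an alkynoate. The two C–O carbons para to each other (diaryl-ether carbon and phenol carbon), with the ester-oxygen carbon and the C-methyl carbon between them, come from 4-(benzyloxy)-3-methyl-2-(triisopropylsilyloxy)furan. The vicinal lactone-carbonyl and lactol carbons come from ethyl 4,4-diethoxybut-2-ynoate. A [4+2] cycloaddition and opening of the oxygen bridge form both C–C bonds, close ring B and leave its three oxygens differentiated (free OH, benzyl ether, silyl ether). Ring A is then attached by SNAr, the seven-membered lactone (ring C) is closed, and the labile lactol stereocentre is set last by a lipase.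

Key step: step 5

Assumption: the C1 lactol (a 3-hydroxyphthalide) can epimerise by ring opening to the formyl acid, mainly under base; the (R) enantiomer is therefore released last, under neutral cold conditions, and is taken to be isolable as a solid. The (R) preference of the chosen lipase is assumed and would be confirmed on the racemate.

Design choices: the furan carries a triisopropylsilyl group, which should resist the base and fluoride of step 9 and silyl transfer in step 5 better than smaller silyl groups. Ring A carries a benzyl ester, so that one hydrogenolysis frees both partners of the lactonisation.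

Step 1
Reactants: 1 ethyl 2-methyl-3-oxobutanoate
Product: 3 4-hydroxy-3-methylfuran-2(5H)-one (3-methyltetronic acid), via ethyl 4-bromo-2-methyl-3-oxobutanoate 2 (not isolated)
Conditions: Br2 (1.0 equiv), CHCl3, 0 °C → rt, 16 h; evaporate; neat, 120 °C, 3 h
Reagents that add atoms: none
Why: Ketone bromination equilibrated by the HBr formed should place bromine on the terminal methyl, and on heating the ester oxygen displaces bromide (5-exo-tet) with loss of bromoethane, the classical tetronic acid cyclisation.

Step 2
Reactants: 3 4-hydroxy-3-methylfuran-2(5H)-one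
Product: 4 4-(benzyloxy)-3-methylfuran-2(5H)-one
Conditions: BnOH, PPh3, DIAD, THF, 0 °C → rt
Reagents that add atoms: benzyl alcohol, OCc1ccccc1
Why: The vinylogous acid is acidic enough to serve as a Mitsunobu pronucleophile and should be alkylated on the 4-oxygen, which avoids the C-alkylation seen with benzyl halides and base.

Step 3
Reactants: 4 4-(benzyloxy)-3-methylfuran-2(5H)-one
Product: 5 4-(benzyloxy)-3-methyl-2-(triisopropylsilyloxy)furan
Conditions: TIPSOTf, Et3N, CH2Cl2, 0 °C; filtration through basic alumina
Reagents that add atoms: triisopropylsilyl trifluoromethanesulfonate, CC(C)[Si](C(C)C)(C(C)C)OS(=O)(=O)C(F)(F)F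
Why: Soft enolisation (silylation of the lactone carbonyl oxygen, then loss of a C5 proton to the amine) should give the aromatic 2-silyloxyfuran, the standard silyl dienol ether formation of butenolides.

Step 4
Reactants: 6 3,3-diethoxyprop-1-yne
Product: 8 ethyl 4,4-diethoxybut-2-ynoate, via lithium 3,3-diethoxyprop-1-ynide 7 (not isolated)
Conditions: n-BuLi, THF, −78 °C; ClCO2Et, −78 → 0 °C
Reagents that add atoms: ethyl chloroformate, CCOC(=O)Cl
Why: Deprotonation of the terminal alkyne and acylation of the acetylide with a chloroformate is a routine alkynoate synthesis, and the acetal is inert to base.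

Step 5
Reactants: 5 4-(benzyloxy)-3-methyl-2-(triisopropylsilyloxy)furan; 8 ethyl 4,4-diethoxybut-2-ynoate
Product: 10 ethyl 4-(benzyloxy)-2-(diethoxymethyl)-3-hydroxy-5-methyl-6-(triisopropylsilyloxy)benzoate, via oxa-bridged cycloadduct 9 (not isolated)
Conditions: 5 (1.3 equiv), toluene, 90 °C, sealed tube; chromatography on Et3N-deactivated silica
Reagents that add atoms: none
Why: A normal-electron-demand [4+2] cycloaddition (Diels–Alder reaction of a 2-silyloxyfuran with an alkynoate, possibly asynchronous to the point of a vinylogous Mukaiyama–Michael addition followed by closure) joins furan C5 to the alkyne carbon beta to the ester and furan C2 to the ester-bearing carbon, giving the oxa-bridged diene 9. The bridge then ionises at the C–O bond of the silyloxy-bearing bridgehead, where the cation is oxygen-stabilised, and loss of the only bridgehead proton aromatises the ring, so the bridge oxygen ends as the free phenol para to the silyl ether. The closest known reaction type is the benzannulation of 2-silyloxyfurans with acetylenic esters to hydroquinone monoethers. Ring B is closed by intermolecular suprafacial addition of the furan diene across the alkyne; the two bridgehead stereocentres of 9 disappear on aromatisation, so no stereocentre has to be controlled. The step needs regioselectivity, which is secured because the ester alone polarises the alkyne (the second carbonyl is masked as an acetal) and the unsubstituted furan terminus is the most nucleophilic diene carbon, activated through the diene by the 2-silyloxy group and directly by the 4-benzyloxy enol ether. The direction of bridge opening is fixed because only one bridgehead carries a cation-stabilising oxygen and only the other carries a hydrogen.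

Step 6
Reactants: 11 1-fluoro-3-methoxy-5-methylbenzene
Product: 13 2-fluoro-6-methoxy-4-methylbenzaldehyde, via 2-fluoro-6-methoxy-4-methylphenyllithium 12 (not isolated)
Conditions: n-BuLi, THF, −78 °C; DMF, −78 → 0 °C; aq. HCl
Reagents that add atoms: N,N-dimethylformamide, CN(C)C=O
Why: Directed ortho-metalation should occur at the most acidic ring position, flanked by fluorine and methoxy, and the aryllithium is formylated by DMF.

Step 7
Reactants: 13 2-fluoro-6-methoxy-4-methylbenzaldehyde
Product: 14 3-bromo-2-fluoro-6-methoxy-4-methylbenzaldehyde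
Conditions: NBS, DMF, rt, dark
Reagents that add atoms: N-bromosuccinimide, O=C1CCC(=O)N1Br
Why: Electrophilic aromatic bromination should go para to the methoxy group (also ortho to methyl and meta to formyl), the other free position being ortho to methoxy and more crowded.

Step 8
Reactants: 14 3-bromo-2-fluoro-6-methoxy-4-methylbenzaldehyde
Product: 15 benzyl 2-fluoro-3-formyl-4-methoxy-6-methylbenzoate
Conditions: Pd(OAc)2 (cat.), Xantphos, CO (1 atm), BnOH, Et3N, toluene, 90 °C
Reagents that add atoms: carbon monoxide, [C-]#[O+]; benzyl alcohol, OCc1ccccc1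
Why: Palladium-catalysed alkoxycarbonylation of the aryl bromide (oxidative addition, CO insertion, alcoholysis) tolerates the aldehyde and the C–F bond, and the weak amine base generates no alkoxide that could displace fluoride.

Step 9
Reactants: 10 ethyl 4-(benzyloxy)-2-(diethoxymethyl)-3-hydroxy-5-methyl-6-(triisopropylsilyloxy)benzoate; 15 benzyl 2-fluoro-3-formyl-4-methoxy-6-methylbenzoate
Product: 17 benzyl 2-[6-(benzyloxy)-2-(diethoxymethyl)-3-(ethoxycarbonyl)-5-methyl-4-(triisopropylsilyloxy)phenoxy]-3-formyl-4-methoxy-6-methylbenzoate, via sodium phenoxide 16 (not isolated)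
Conditions: NaH (1.0 equiv), THF, 0 °C; 15, DMF, 55 °C
Reagents that add atoms: none
Why: Nucleophilic aromatic substitution (addition–elimination) should proceed at the C–F carbon activated by an ortho formyl and an ortho ester group, and the fluoride leaves as insoluble NaF, which spares the aryl silyl ether.

Step 10
Reactants: 17 the diaryl ether of step 9
Product: 18 2-[2-(diethoxymethyl)-3-(ethoxycarbonyl)-6-hydroxy-5-methyl-4-(triisopropylsilyloxy)phenoxy]-3-formyl-4-methoxy-6-methylbenzoic acid
Conditions: H2 (1 atm), Pd/C (10 wt%), EtOAc, rt, stopped after two equivalents of H2; crude used at once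
Reagents that add atoms: none
Why: Catalytic hydrogenolysis cleaves the aryl benzyl ether and the benzyl ester much faster than it reduces the hindered benzaldehyde flanked by two ortho substituents and conjugated to the methoxy donor, and the neutral medium leaves the acetal and silyl ether intact.

Step 11
Reactants: 18 the hydroxy acid of step 10
Product: 19 ethyl 6-(diethoxymethyl)-4-formyl-3-methoxy-1,9-dimethyl-11-oxo-8-(triisopropylsilyloxy)-11H-dibenzo[b,e][1,4]dioxepine-7-carboxylate
Conditions: DCC, DMAP (cat.), CH2Cl2 (0.005 M), 0 °C → rt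
Reagents that add atoms: none
Why: Carbodiimide-mediated (Steglich-type) lactonisation of a 2'-hydroxy diaryl ether 2-carboxylic acid is the standard closure of the seven-membered depsidone ring, and it is neutral enough for the acetal.

Step 12
Reactants: 19 the depsidone aldehyde of step 11
Product: 20 ethyl 6-(diethoxymethyl)-4-(hydroxymethyl)-3-methoxy-1,9-dimethyl-11-oxo-8-(triisopropylsilyloxy)-11H-dibenzo[b,e][1,4]dioxepine-7-carboxylate
Conditions: NaBH4, THF/EtOH, −20 °C; AcOH quench
Reagents that add atoms: none
Why: Borohydride reduction of the only aldehyde is much faster at low temperature than attack on the hindered aryl lactone or the ethyl ester, and ethanol as cosolvent makes any alkoxide exchange at the ethyl ester and diethyl acetal degenerate.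

Step 13
Reactants: 20 the depsidone alcohol of step 12
Product: 22 racemic 1,4-dihydroxy-11-(hydroxymethyl)-10-methoxy-5,8-dimethyl-1H-isobenzofuro[4,5-b][1,4]benzodioxepine-3,7-dione, via desilylated phenol 21 (not isolated)
Conditions: TBAF, AcOH (1:1), THF, 0 °C → rt; then 1 M aq. H2SO4, 45 °C
Reagents that add atoms: water, O
Why: Buffered fluoride desilylation frees the phenol without opening the aryl lactone, and acid-catalysed acetal hydrolysis with neighbouring-group participation of the ortho ester carbonyl (5-exo capture of the oxocarbenium, loss of ethanol) should give the 3-hydroxyphthalide, as the racemate because nothing biases the new hemiacetal carbon.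

Step 14
Reactants: 22 the racemic lactol of step 13
Product: 23 (1R)-1-acetoxy-11-(acetoxymethyl)-4-hydroxy-10-methoxy-5,8-dimethyl-1H-isobenzofuro[4,5-b][1,4]benzodioxepine-3,7-dione
Conditions: immobilised Burkholderia cepacia lipase, vinyl acetate, Et3N (cat.), toluene/THF, 35 °C
Reagents that add atoms: vinyl acetate, CC(=O)OC=C
Why: Lipase-catalysed acylative dynamic kinetic resolution of a lactol: the hemiacetal racemises through the open formyl carboxylate under the amine while the enzyme active site acylates only the (R)-lactol, which sets C1 under catalyst control; the primary alcohol is acetylated as well and the hindered hydrogen-bonded phenol should stay free.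

Step 15
Reactants: 23 the (R)-diacetate of step 14
Product: 24 (1R)-1,4-dihydroxy-11-(hydroxymethyl)-10-methoxy-5,8-dimethyl-1H-isobenzofuro[4,5-b][1,4]benzodioxepine-3,7-dione
Conditions: immobilised Burkholderia cepacia lipase, n-BuOH, MTBE, 5 °C; filtration, crystallisation below 5 °C
Reagents that add atoms: none
Why: Lipase-catalysed alcoholysis cleaves both acetates at the acyl–oxygen bond, so the C1–O bond is untouched and the configuration is retained; the enzyme that made the (R)-acetate is matched to it in the reverse direction, and the base-free cold medium should suppress ring-opening racemisation.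

Compound list
1 | ethyl 2-methyl-3-oxobutanoate (ethyl 2-methylacetoacetate) | CCOC(=O)C(C)C(C)=O | starting material
2 | ethyl 4-bromo-2-methyl-3-oxobutanoate (not isolated) | CCOC(=O)C(C)C(=O)CBr | intermediate
3 | 4-hydroxy-3-methylfuran-2(5H)-one (3-methyltetronic acid) | CC1=C(O)COC1=O | intermediate
4 | 4-(benzyloxy)-3-methylfuran-2(5H)-one | CC1=C(OCc2ccccc2)COC1=O | intermediate
5 | 4-(benzyloxy)-3-methyl-2-(triisopropylsilyloxy)furan | CC(C)[Si](Oc1occ(OCc2ccccc2)c1C)(C(C)C)C(C)C | intermediate
6 | 3,3-diethoxyprop-1-yne | C#CC(OCC)OCC | starting material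
7 | lithium 3,3-diethoxyprop-1-ynide (not isolated) | [Li]C#CC(OCC)OCC | intermediate
8 | ethyl 4,4-diethoxybut-2-ynoate | CCOC(=O)C#CC(OCC)OCC | intermediate
9 | ethyl 5-(benzyloxy)-3-(diethoxymethyl)-6-methyl-1-(triisopropylsilyloxy)-7-oxabicyclo[2.2.1]hepta-2,5-diene-2-carboxylate (racemic oxa-bridged cycloadduct, not isolated) | CCOC(=O)C1=C(C(OCC)OCC)C2OC1(O[Si](C(C)C)(C(C)C)C(C)C)C(C)=C2OCc1ccccc1 | intermediate
10 | ethyl 4-(benzyloxy)-2-(diethoxymethyl)-3-hydroxy-5-methyl-6-(triisopropylsilyloxy)benzoate | CCOC(=O)c1c(O[Si](C(C)C)(C(C)C)C(C)C)c(C)c(OCc2ccccc2)c(O)c1C(OCC)OCC | intermediate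
11 | 1-fluoro-3-methoxy-5-methylbenzene | COc1cc(C)cc(F)c1 | starting material
12 | 2-fluoro-6-methoxy-4-methylphenyllithium (not isolated) | [Li]c1c(F)cc(C)cc1OC | intermediate
13 | 2-fluoro-6-methoxy-4-methylbenzaldehyde | COc1cc(C)cc(F)c1C=O | intermediate
14 | 3-bromo-2-fluoro-6-methoxy-4-methylbenzaldehyde | COc1cc(C)c(Br)c(F)c1C=O | intermediate
15 | benzyl 2-fluoro-3-formyl-4-methoxy-6-methylbenzoate | COc1cc(C)c(C(=O)OCc2ccccc2)c(F)c1C=O | intermediate
16 | sodium 6-(benzyloxy)-2-(diethoxymethyl)-3-(ethoxycarbonyl)-5-methyl-4-(triisopropylsilyloxy)phenoxide (not isolated) | [Na+].CCOC(=O)c1c(O[Si](C(C)C)(C(C)C)C(C)C)c(C)c(OCc2ccccc2)c([O-])c1C(OCC)OCC | intermediate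
17 | benzyl 2-[6-(benzyloxy)-2-(diethoxymethyl)-3-(ethoxycarbonyl)-5-methyl-4-(triisopropylsilyloxy)phenoxy]-3-formyl-4-methoxy-6-methylbenzoate | COc1cc(C)c(C(=O)OCc2ccccc2)c(Oc2c(OCc3ccccc3)c(C)c(O[Si](C(C)C)(C(C)C)C(C)C)c(C(=O)OCC)c2C(OCC)OCC)c1C=O | intermediate
18 | 2-[2-(diethoxymethyl)-3-(ethoxycarbonyl)-6-hydroxy-5-methyl-4-(triisopropylsilyloxy)phenoxy]-3-formyl-4-methoxy-6-methylbenzoic acid | COc1cc(C)c(C(=O)O)c(Oc2c(O)c(C)c(O[Si](C(C)C)(C(C)C)C(C)C)c(C(=O)OCC)c2C(OCC)OCC)c1C=O | intermediate
19 | ethyl 6-(diethoxymethyl)-4-formyl-3-methoxy-1,9-dimethyl-11-oxo-8-(triisopropylsilyloxy)-11H-dibenzo[b,e][1,4]dioxepine-7-carboxylate | COc1cc(C)c2c(c1C=O)Oc1c(c(C)c(O[Si](C(C)C)(C(C)C)C(C)C)c(C(=O)OCC)c1C(OCC)OCC)OC2=O | intermediate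
20 | ethyl 6-(diethoxymethyl)-4-(hydroxymethyl)-3-methoxy-1,9-dimethyl-11-oxo-8-(triisopropylsilyloxy)-11H-dibenzo[b,e][1,4]dioxepine-7-carboxylate | COc1cc(C)c2c(c1CO)Oc1c(c(C)c(O[Si](C(C)C)(C(C)C)C(C)C)c(C(=O)OCC)c1C(OCC)OCC)OC2=O | intermediate
21 | ethyl 6-(diethoxymethyl)-8-hydroxy-4-(hydroxymethyl)-3-methoxy-1,9-dimethyl-11-oxo-11H-dibenzo[b,e][1,4]dioxepine-7-carboxylate (not isolated) | COc1cc(C)c2c(c1CO)Oc1c(c(C)c(O)c(C(=O)OCC)c1C(OCC)OCC)OC2=O | intermediate
22 | racemic 1,4-dihydroxy-11-(hydroxymethyl)-10-methoxy-5,8-dimethyl-1H-isobenzofuro[4,5-b][1,4]benzodioxepine-3,7-dione | COc1cc(C)c2c(c1CO)Oc1c(c(C)c(O)c3c1C(O)OC3=O)OC2=O | intermediate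
23 | (1R)-1-acetoxy-11-(acetoxymethyl)-4-hydroxy-10-methoxy-5,8-dimethyl-1H-isobenzofuro[4,5-b][1,4]benzodioxepine-3,7-dione | COc1cc(C)c2c(c1COC(C)=O)Oc1c(c(C)c(O)c3c1[C@H](OC(C)=O)OC3=O)OC2=O | intermediate
24 | (1R)-1,4-dihydroxy-11-(hydroxymethyl)-10-methoxy-5,8-dimethyl-1H-isobenzofuro[4,5-b][1,4]benzodioxepine-3,7-dione | COc1cc(C)c2c(c1CO)Oc1c(c(C)c(O)c3c1[C@H](O)OC3=O)OC2=O | target

Total step count: 15. Longest linear sequence: 11 steps (steps 1, 2, 3, 5, 9, 10, 11, 12, 13, 14, 15); steps 4 and 6–8 are side branches.

Steps most likely to fail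

Step 5. The cycloaddition of the mono-activated alkyne may be slower than thermal decomposition or silyl loss of the furan, or conjugate addition may occur without ring closure. The fallback sets out from 4 and 8 and replaces the thermal cycloaddition by an anionic Michael–Dieckmann annulation. LDA (THF, −78 °C) converts 4 into lithium 4-(benzyloxy)-3-methylfuran-2-olate F1, whose C5 adds to the beta carbon of 8. The resulting allenolate attacks the lactone carbonyl, the bridged alkoxide collapses and tautomerises, and aqueous NH4Cl should give ethyl 4-(benzyloxy)-2-(diethoxymethyl)-3,6-dihydroxy-5-methylbenzoate F2. Its 6-OH is chelated to the ester, so SNAr with 15 (K2CO3, DMF, 60 °C) should take place at the 3-OH and give benzyl 2-[6-(benzyloxy)-2-(diethoxymethyl)-3-(ethoxycarbonyl)-4-hydroxy-5-methylphenoxy]-3-formyl-4-methoxy-6-methylbenzoate F3. Silylation (TIPSCl, imidazole, DMF, 50 °C) comes back to the route at 17.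

Step 9. Addition of the doubly ortho-substituted phenoxide to the crowded C–F carbon may be slow enough for acyl transfer from the benzyl ester or loss of the silyl group to compete. The fallback sets out from 16 (made from 10 as in step 9) and 14, whose flanking bromine is smaller than the ester and cannot act as an acyl donor. SNAr (DMF, 80 °C) should give ethyl 4-(benzyloxy)-3-(2-bromo-6-formyl-5-methoxy-3-methylphenoxy)-2-(diethoxymethyl)-5-methyl-6-(triisopropylsilyloxy)benzoate F4. Benzyloxycarbonylation of its aryl bromide under the conditions of step 8 (Pd(OAc)2, Xantphos, CO, BnOH, Et3N) comes back to the route at 17.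

Step 14. The enzyme may not accept the crowded lactol, or may acylate it with low or opposite enantioselection. The fallback sets out from 22 and uses a small-molecule acylative dynamic kinetic resolution: a chiral isothiourea acyl-transfer catalyst (the HyperBTM enantiomer that gives the (R)-ester), isobutyric anhydride and iPr2NEt in CH2Cl2. This should give (1R)-4-hydroxy-1-(isobutyryloxy)-11-(isobutyryloxymethyl)-10-methoxy-5,8-dimethyl-1H-isobenzofuro[4,5-b][1,4]benzodioxepine-3,7-dione F5. Its two esters are then removed by lipase alcoholysis (Candida antarctica lipase B, n-BuOH, MTBE, 5 °C), which comes back to the route at 24.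

Further compounds
F1 | step 5 | lithium 4-(benzyloxy)-3-methylfuran-2-olate | [Li+].[O-]c1occ(OCc2ccccc2)c1C
F2 | step 5 | ethyl 4-(benzyloxy)-2-(diethoxymethyl)-3,6-dihydroxy-5-methylbenzoate | CCOC(=O)c1c(O)c(C)c(OCc2ccccc2)c(O)c1C(OCC)OCC
F3 | step 5 | benzyl 2-[6-(benzyloxy)-2-(diethoxymethyl)-3-(ethoxycarbonyl)-4-hydroxy-5-methylphenoxy]-3-formyl-4-methoxy-6-methylbenzoate | COc1cc(C)c(C(=O)OCc2ccccc2)c(Oc2c(OCc3ccccc3)c(C)c(O)c(C(=O)OCC)c2C(OCC)OCC)c1C=O
F4 | step 9 | ethyl 4-(benzyloxy)-3-(2-bromo-6-formyl-5-methoxy-3-methylphenoxy)-2-(diethoxymethyl)-5-methyl-6-(triisopropylsilyloxy)benzoate | COc1cc(C)c(Br)c(Oc2c(OCc3ccccc3)c(C)c(O[Si](C(C)C)(C(C)C)C(C)C)c(C(=O)OCC)c2C(OCC)OCC)c1C=O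
F5 | step 14 | (1R)-4-hydroxy-1-(isobutyryloxy)-11-(isobutyryloxymethyl)-10-methoxy-5,8-dimethyl-1H-isobenzofuro[4,5-b][1,4]benzodioxepine-3,7-dione | COc1cc(C)c2c(c1COC(=O)C(C)C)Oc1c(c(C)c(O)c3c1[C@H](OC(=O)C(C)C)OC3=O)OC2=O
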